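**Plan**

- Retrosynthetic cuts, in order: the two acetates; C6–C7 (Ni/Cr closure of the ten-membered ring); C4–C5 and C2=C3 (chain growth from a C2 aldehyde); C11–O; then C1–C10 and C13–C14 together, by an intramolecular Diels–Alder reaction of an acyclic ester.
- Enabling feature: the six-membered ring C1/C10/C11/C12/C13/C14 with its C11 carbinol is a cyclohexene (C11=C12) retron. O9 and the sp2 carbon C2 both hang on the C1–C10 bond, so they can be tied as a temporary γ-lactone ring (ester tether O9–C2) that is opened again after the cycloaddition.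
- Forward order: acyclic trienyl ester → bicyclic lactone (six-membered ring plus temporary five-membered ring) → lactone opened and chain C3–C6 added at C2 → ten-membered ring closed last.
- Stereochemistry: C9 from a catalytic asymmetric 2-bromoallylation; C10 and C14 relayed from C9 in the cycloaddition, C1 by epimerisation to the cis lactone; C11 by convex-face epoxidation; Z C2=C3 by Still–Gennari olefination; C6 by ligand-controlled Ni/Cr cyclisation.

Key step: step 6

Remark: locants C1–C14 are those of the target skeleton (ten-membered ring C1–C10; six-membered ring C1, C10, C11, C12, C13, C14); the target is (1S,2Z,6R,9R,10S,11R,14R).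
Remark: in steps 4 and 16 the antipode of the chiral chromium ligand L* is the one that induces the configuration drawn; the sense is to be confirmed on the product (Mosher esters).

**Route**

Step 1
Reactants: 1 4-methylpent-2-ynoic acid
Product: 2 (2Z)-4-methylpent-2-enoic acid
Conditions: H2 (1 atm), Pd/CaCO3 poisoned with Pb(OAc)2, quinoline, EtOAc, rt
Reagents that add atoms: none
Why: Lindlar semi-hydrogenation adds H2 syn on the poisoned Pd surface and should give only the Z acid.

Step 2
Reactants: 3 (2E)-3-methylpent-2-en-4-yn-1-ol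
Product: 4 (2E)-3-methylpenta-2,4-dien-1-ol
Conditions: H2 (1 atm), Pd/CaCO3 poisoned with Pb(OAc)2, quinoline, hexane/EtOAc, 0 °C, stopped after 1 equiv H2
Reagents that add atoms: none
Why: Lindlar semi-hydrogenation of the terminal alkyne to the vinyl group leaves the trisubstituted E olefin untouched.

Step 3
Reactants: 4 (2E)-3-methylpenta-2,4-dien-1-ol
Product: 5 (2E)-3-methylpenta-2,4-dienal
Conditions: MnO2, CH2Cl2, rt; used as a solution
Reagents that add atoms: none
Why: MnO2 oxidation of an allylic alcohol, with the E geometry retained.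

Step 4
Reactants: 5 (2E)-3-methylpenta-2,4-dienal; 6 2,3-dibromoprop-1-ene
Product: 8 (4R,5E)-2-bromo-6-methylocta-1,5,7-trien-4-ol, via trimethylsilyl ether 7 (not isolated)
Conditions: CrCl2 (10 mol%), chiral 2-(4-tert-butyl-oxazolin-2-yl)aryl methanesulfonamide ligand L* (12 mol%), Et3N (20 mol%), Fe(C11H19O2)3 (iron tris(2,2,6,6-tetramethylheptane-3,5-dionate), 2 mol%), Mn powder, Me3SiCl, THF/MeCN, 0 °C; then K2CO3, MeOH, 0 °C
Reagents that add atoms: none
Why: Catalytic asymmetric Nozaki–Hiyama 2-haloallylation, in which the ligand-bound 2-bromoallylchromium adds 1,2 to the enal through a closed six-membered transition state and the ligand fixes the carbinol (C9) as R; the alkenyl bromide is inert to CrCl2 without nickel.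

Step 5
Reactants: 8 (4R,5E)-2-bromo-6-methylocta-1,5,7-trien-4-ol; 2 (2Z)-4-methylpent-2-enoic acid
Product: 9 (4R,5E)-2-bromo-6-methylocta-1,5,7-trien-4-yl (2Z)-4-methylpent-2-enoate
Conditions: DCC, DMAP (5 mol%), CH2Cl2, −20 → 0 °C
Reagents that add atoms: none
Why: Steglich esterification at low temperature, chosen to avoid Z→E isomerisation of the enoate and ionisation of the dienylic carbinol.

Step 6
Reactants: 9 (4R,5E)-2-bromo-6-methylocta-1,5,7-trien-4-yl (2Z)-4-methylpent-2-enoate
Product: 11 (3R,3aR,7R,7aR)-3-(2-bromoprop-2-en-1-yl)-4-methyl-7-(propan-2-yl)-3a,6,7,7a-tetrahydro-2-benzofuran-1(3H)-one (cis-fused), via trans-fused lactone 10 (not isolated)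
Conditions: BHT (5 mol%), toluene (0.02 M), sealed tube, 180 °C; then DBU (1 equiv), 80–110 °C
Reagents that add atoms: none
Why: Thermal concerted suprafacial [4+2] cycloaddition of the diene C10=C11–C12=C13 with the Z enoate C1=C14 held by the ester tether O9–C2(=O), a type 1 intramolecular Diels–Alder reaction of the ester-linked 1,3,8-nonatriene (pentadienyl acrylate) class, followed in the same pot by base epimerisation α to the lactone carbonyl. The carbocycle closes as a six-membered ring by [4+2], and the tether becomes a five-membered γ-lactone fused at C1–C10, first trans (tether exo) and cis after DBU. C10 is set by C9: allylic 1,3-strain with the C11 methyl forces H9 into the diene plane, so the ester oxygen and with it the dienophile can reach one diene face only, which gives the target configuration at C10 from 9R. C14 is set by the Z geometry together with the exo mode, in which the tether carbonyl and the isopropyl group both point away from the diene; the slight exo preference of short ester tethers and the steric exo preference of a β-alkyl group reinforce each other here, as they would not in the E ester, and place isopropyl trans to C9. C1 is then corrected thermodynamically, because the trans-fused lactone 10 carries an axial isopropyl group and a strained trans 5/6 fusion, so enolisation funnels it to the cis-fused 11 with C2 and isopropyl trans-diequatorial. Regiochemistry needs no electronic bias, since the three-atom tether allows only the C1–C10/C13–C14 mode.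

Step 7
Reactants: 11 cis-fused lactone
Product: 12 C11–C12 epoxide of 11 (oxirane on the face of H1 and H10)
Conditions: mCPBA, NaHCO3, CH2Cl2, 0 °C
Reagents that add atoms: mCPBA, O=C(OO)c1cccc(Cl)c1
Why: Prilezhaev epoxidation of the only electron-rich olefin (the 2-bromoalkene is deactivated), from the convex face of the cis-fused bicycle and anti to the pseudoaxial C10–C9 bond, which places the C11 oxygen on the face of H10.

Step 8
Reactants: 12 epoxy lactone
Product: 13 triol (C2 primary, C9 secondary, C11 tertiary alcohol; alkenyl bromide intact)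
Conditions: LiBHEt3 (5 equiv), THF, 0 °C → rt; then H2O
Reagents that add atoms: none
Why: The borohydride reduces the lactone to the C2/C9 diol and opens the epoxide by SN2 attack of hydride at the secondary carbon C12 (trans-diaxial), so the C11 tertiary alcohol keeps the epoxide configuration; alkenyl bromides are not reduced by this reagent.

Step 9
Reactants: 13 triol
Product: 14 tris(triethylsilyl) ether of 13
Conditions: Et3SiOSO2CF3 (3.5 equiv), 2,6-lutidine, CH2Cl2, −78 → 0 °C
Reagents that add atoms: triethylsilyl triflate, CC[Si](CC)(CC)OS(=O)(=O)C(F)(F)F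
Why: Exhaustive silylation with the silyl triflate, which also reaches the tertiary alcohol and lets step 11 tell the primary oxygen from the secondary one.

Step 10
Reactants: 14 tris(triethylsilyl) ether, alkenyl bromide
Product: 15 the corresponding alkenyl iodide
Conditions: CuI (10 mol%), trans-N,N'-dimethylcyclohexane-1,2-diamine (20 mol%), NaI (3 equiv), dioxane, 110 °C
Reagents that add atoms: sodium iodide, [Na+].[I-]
Why: Copper-catalysed halogen exchange (alkenyl Finkelstein reaction) gives the iodide needed for the Ni/Cr coupling, with no stereocentre touched.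

Step 11
Reactants: 15 tris(triethylsilyl) ether, alkenyl iodide
Product: 16 C2 aldehyde (C9 and C11 triethylsilyl ethers retained)
Conditions: (COCl)2, DMSO, CH2Cl2, −78 → −30 °C; then Et3N, −78 °C → rt
Reagents that add atoms: none
Why: Under Swern conditions the primary triethylsilyl ether is cleaved and oxidised directly, because chlorodimethylsulfonium attacks the least hindered Si–O bond, while the secondary and tertiary silyl ethers persist; the low temperature protects C1 from epimerisation.

Step 12
Reactants: 16 C2 aldehyde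
Product: 17 methyl (2Z)-2-methylalk-2-enoate (C2=C3 Z, ester carbon = C4)
Conditions: methyl 2-[bis(2,2,2-trifluoroethoxy)phosphoryl]propanoate, KN(SiMe3)2, 18-crown-6, THF, −78 °C
Reagents that add atoms: methyl 2-[bis(2,2,2-trifluoroethoxy)phosphoryl]propanoate, COC(=O)C(C)P(=O)(OCC(F)(F)F)OCC(F)(F)F
Why: In the Still–Gennari olefination the trifluoroethyl phosphonate eliminates fast from the kinetically formed adduct and should give the Z α-methyl enoate, that is C4 cis to C1 across C2=C3.

Step 13
Reactants: 17 Z enoate
Product: 18 Z allylic alcohol (C4–OH)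
Conditions: i-Bu2AlH (2.5 equiv), CH2Cl2, −78 °C; Rochelle salt work-up
Reagents that add atoms: none
Why: 1,2-Reduction of the enoate by the aluminium hydride at low temperature, with olefin geometry, alkenyl iodide and silyl ethers retained.

Step 14
Reactants: 18 Z allylic alcohol
Product: 19 Z allylic bromide (C4–Br)
Conditions: CBr4, PPh3, 2,6-lutidine (0.2 equiv), CH2Cl2, −20 °C
Reagents that add atoms: carbon tetrabromide, BrC(Br)(Br)Br
Why: Appel bromination of the primary allylic alcohol by SN2 displacement of the oxyphosphonium, with Z geometry retained.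

Step 15
Reactants: 19 Z allylic bromide; 20 acetaldehyde N,N-dimethylhydrazone
Product: 22 C6 aldehyde (chain C2=C3(CH3)–C4H2–C5H2–C6HO), via alkylated hydrazone 21 (not isolated)
Conditions: 20, LiN(iPr)2, THF, 0 °C; then 19, −78 → 0 °C; then Cu(OAc)2, THF/H2O (pH 7), rt
Reagents that add atoms: water, O
Why: Corey–Enders alkylation, in which the lithiated hydrazone (an acetaldehyde enolate equivalent) displaces the allylic bromide by SN2 and adds C5 and C6, and neutral copper-assisted hydrolysis unmasks the aldehyde without harming the silyl ethers.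

Step 16
Reactants: 22 C6 aldehyde with C7 alkenyl iodide
Product: 23 bicyclic (6R)-allylic alcohol (ten-membered ring closed; C9 and C11 triethylsilyl ethers)
Conditions: CrCl2 (4 equiv), chiral oxazolinyl-aryl sulfonamide ligand L* (4.4 equiv), Et3N (4.4 equiv), NiCl2 (10 mol%), THF, rt, slow addition of 22 (final 2 mM)
Reagents that add atoms: none
Why: Intramolecular Nozaki–Hiyama–Kishi reaction, in which nickel inserts into the alkenyl iodide, the alkenyl group passes to chromium and adds to the aldehyde, closing the ten-membered ring at C6–C7 (helped by the Z olefin and the gauche C1/C10 substituents); the chiral ligand on chromium is chosen to deliver the 6R carbinol.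

Step 17
Reactants: 23 bis(triethylsilyl) ether
Product: 24 C6,C9,C11-triol
Conditions: Bu4NF, THF, rt → 40 °C
Reagents that add atoms: none
Why: Fluoride cleaves both silyl ethers under basic conditions that leave the allylic alcohol and both olefins untouched.

Step 18
Reactants: 24 triol
Product: 25 target diacetate
Conditions: Ac2O, pyridine, DMAP (5 mol%), CH2Cl2, 0 °C → rt, stopped at the diacetate
Reagents that add atoms: acetic anhydride, CC(=O)OC(C)=O
Why: Acetylation of the two secondary alcohols, while the hindered axial tertiary C11 alcohol should not react under these conditions.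

**Compound list**

1 | 4-methylpent-2-ynoic acid | CC(C)C#CC(=O)O | starting material
2 | (2Z)-4-methylpent-2-enoic acid | CC(C)/C=C\C(=O)O | intermediate
3 | (2E)-3-methylpent-2-en-4-yn-1-ol | C#C/C(C)=C/CO | starting material
4 | (2E)-3-methylpenta-2,4-dien-1-ol | C=C/C(C)=C/CO | intermediate
5 | (2E)-3-methylpenta-2,4-dienal | C=C/C(C)=C/C=O | intermediate
6 | 2,3-dibromoprop-1-ene | C=C(Br)CBr | starting material
7 | trimethylsilyl ether of 8 | C=C(Br)C[C@@H](O[Si](C)(C)C)/C=C(\C)C=C | intermediate
8 | (4R,5E)-2-bromo-6-methylocta-1,5,7-trien-4-ol | C=C(Br)C[C@@H](O)/C=C(\C)C=C | intermediate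
9 | (4R,5E)-2-bromo-6-methylocta-1,5,7-trien-4-yl (2Z)-4-methylpent-2-enoate | C=C(Br)C[C@@H](OC(=O)/C=C\C(C)C)/C=C(\C)C=C | intermediate
10 | (3R,3aR,7R,7aS)-3-(2-bromoprop-2-en-1-yl)-4-methyl-7-(propan-2-yl)-3a,6,7,7a-tetrahydro-2-benzofuran-1(3H)-one (trans-fused) | C=C(Br)C[C@H]1OC(=O)[C@H]2[C@@H](C(C)C)CC=C(C)[C@H]12 | intermediate
11 | (3R,3aR,7R,7aR)-3-(2-bromoprop-2-en-1-yl)-4-methyl-7-(propan-2-yl)-3a,6,7,7a-tetrahydro-2-benzofuran-1(3H)-one (cis-fused) | C=C(Br)C[C@H]1OC(=O)[C@@H]2[C@@H](C(C)C)CC=C(C)[C@H]12 | intermediate
12 | C11–C12 epoxide of 11, oxirane cis to H1 and H10 | C=C(Br)C[C@H]1OC(=O)[C@@H]2[C@@H](C(C)C)C[C@H]3O[C@@]3(C)[C@H]12 | intermediate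
13 | triol: cyclohexane with CH2OH on C1, (R)-CH(OH)CH2C(Br)=CH2 on C10, OH and CH3 on C11, isopropyl on C14, ring centres as in 25 | C=C(Br)C[C@@H](O)[C@H]1[C@](C)(O)CC[C@H](C(C)C)[C@H]1CO | intermediate
14 | tris(triethylsilyl) ether of 13 | C=C(Br)C[C@@H](O[Si](CC)(CC)CC)[C@H]1[C@](C)(O[Si](CC)(CC)CC)CC[C@H](C(C)C)[C@H]1CO[Si](CC)(CC)CC | intermediate
15 | alkenyl iodide analogue of 14 | C=C(I)C[C@@H](O[Si](CC)(CC)CC)[C@H]1[C@](C)(O[Si](CC)(CC)CC)CC[C@H](C(C)C)[C@H]1CO[Si](CC)(CC)CC | intermediate
16 | C2 aldehyde, C9/C11 bis(triethylsilyl) ether, C7 iodide | C=C(I)C[C@@H](O[Si](CC)(CC)CC)[C@H]1[C@](C)(O[Si](CC)(CC)CC)CC[C@H](C(C)C)[C@H]1C=O | intermediate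
17 | methyl (2Z)-2-methylprop-2-enoate on C1 (C2=C3 Z, C4 ester) | C=C(I)C[C@@H](O[Si](CC)(CC)CC)[C@H]1[C@](C)(O[Si](CC)(CC)CC)CC[C@H](C(C)C)[C@H]1/C=C(/C)C(=O)OC | intermediate
18 | Z allylic alcohol (C4–OH) | C=C(I)C[C@@H](O[Si](CC)(CC)CC)[C@H]1[C@](C)(O[Si](CC)(CC)CC)CC[C@H](C(C)C)[C@H]1/C=C(/C)CO | intermediate
19 | Z allylic bromide (C4–Br) | C=C(I)C[C@@H](O[Si](CC)(CC)CC)[C@H]1[C@](C)(O[Si](CC)(CC)CC)CC[C@H](C(C)C)[C@H]1/C=C(/C)CBr | intermediate
20 | acetaldehyde N,N-dimethylhydrazone | CC=NN(C)C | starting material
21 | N,N-dimethylhydrazone of 22 | C=C(I)C[C@@H](O[Si](CC)(CC)CC)[C@H]1[C@](C)(O[Si](CC)(CC)CC)CC[C@H](C(C)C)[C@H]1/C=C(/C)CCC=NN(C)C | intermediate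
22 | C6 aldehyde with Z C2=C3 and C7 iodide | C=C(I)C[C@@H](O[Si](CC)(CC)CC)[C@H]1[C@](C)(O[Si](CC)(CC)CC)CC[C@H](C(C)C)[C@H]1/C=C(/C)CCC=O | intermediate
23 | bicyclic (6R)-alcohol, C9/C11 bis(triethylsilyl) ether | C=C1C[C@@H](O[Si](CC)(CC)CC)[C@@H]2[C@H](/C=C(/C)CC[C@H]1O)[C@@H](C(C)C)CC[C@@]2(C)O[Si](CC)(CC)CC | intermediate
24 | bicyclic C6,C9,C11-triol | C=C1C[C@@H](O)[C@@H]2[C@H](/C=C(/C)CC[C@H]1O)[C@@H](C(C)C)CC[C@@]2(C)O | intermediate
25 | CNP0303839.1, (1S,2Z,6R,9R,10S,11R,14R)-6,9-diacetate | C=C1C[C@@H](OC(C)=O)[C@@H]2[C@H](/C=C(/C)CC[C@H]1OC(C)=O)[C@@H](C(C)C)CC[C@@]2(C)O | target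

**Count and risks**

Total steps: 18 (step 1 is a one-step side branch). Longest linear sequence: 17 steps (3 → 25, steps 2–18).

Step 6. The hindered Z enoate may cyclise too slowly, so that thermal deconjugation by 1,5-hydrogen shift or Z→E isomerisation competes, or exo/endo discrimination may be incomplete; either erodes the relay to C14. The fallback sets out from 8 and returns at 11, and replaces kinetic exo control by thermodynamic control of both new carbon centres. Carbinol 8 is esterified (DCC, DMAP) with (2E)-4-oxopent-2-enoic acid to (4R,5E)-2-bromo-6-methylocta-1,5,7-trien-4-yl (2E)-4-oxopent-2-enoate F1, whose doubly activated dienophile should cyclise below 100 °C. DBU then equilibrates C1 (α to the lactone) and C14 (α to the ketone) to the cis-fused lactone with an equatorial C14 acetyl group, keto lactone F2. Wittig methylenation with Ph3P=CH2 gives the isopropenyl lactone F3, and hydrogenation of this least hindered olefin with H2 and RhCl(PPh3)3 (or with diimide) gives 11.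

Step 16. Closure of the strained ten-membered ring may be slow, so that oligomerisation or protonation of the alkenylchromium takes over, and facial control at C6 may be weak. The fallback sets out from 22 and returns at 23, and changes the ring-closing event to an anionic acylation followed by a reagent-controlled reduction. Aldehyde 22 is oxidised (NaClO2, NaH2PO4, 2-methylbut-2-ene) to the carboxylic acid F4 and coupled with N,O-dimethylhydroxylamine (EDC) to the Weinreb amide F5. Iodine–lithium exchange with t-BuLi at −100 °C under high dilution and attack of the alkenyllithium on the amide give the bicyclic enone F6, and CBS reduction with the (S)-methyl oxazaborolidine and catecholborane gives 23. If step 16 closes the ring but gives the wrong C6 epimer, that epimer can be oxidised to the same enone F6.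

Step 12. Olefination of the doubly flanked aldehyde may be sluggish, with erosion of Z selectivity or epimerisation at C1 under the basic conditions. The fallback sets out from 14 and returns at 18, and builds the Z allylic alcohol by β-oxido ylide hydroxymethylation before the halogen exchange. Bromide 14 is oxidised under the Swern conditions of step 11 to the bromo aldehyde F7. Ph3P=CHCH3 at −78 °C, then PhLi, then paraformaldehyde (Wittig–Schlosser β-oxido ylide sequence; the alkenyl bromide exchanges only slowly with PhLi at this temperature) gives the Z allylic alcohol F8 with CH2OH cis to C1. CuI/NaI exchange as in step 10 then gives 18.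

**Further compounds**

F1 | step 6 | (4R,5E)-2-bromo-6-methylocta-1,5,7-trien-4-yl (2E)-4-oxopent-2-enoate | C=C(Br)C[C@@H](OC(=O)/C=C/C(C)=O)/C=C(\C)C=C
F2 | step 6 | cis-fused lactone as 11 with acetyl in place of isopropyl at C14 | C=C(Br)C[C@H]1OC(=O)[C@@H]2[C@@H](C(C)=O)CC=C(C)[C@H]12
F3 | step 6 | cis-fused lactone as 11 with isopropenyl in place of isopropyl at C14 | C=C(Br)C[C@H]1OC(=O)[C@@H]2[C@@H](C(C)=C)CC=C(C)[C@H]12
F4 | step 16 | C6 carboxylic acid corresponding to aldehyde 22 | C=C(I)C[C@@H](O[Si](CC)(CC)CC)[C@H]1[C@](C)(O[Si](CC)(CC)CC)CC[C@H](C(C)C)[C@H]1/C=C(/C)CCC(=O)O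
F5 | step 16 | N-methoxy-N-methylamide of F4 | C=C(I)C[C@@H](O[Si](CC)(CC)CC)[C@H]1[C@](C)(O[Si](CC)(CC)CC)CC[C@H](C(C)C)[C@H]1/C=C(/C)CCC(=O)N(C)OC
F6 | step 16 | bicyclic C6 ketone (enone with the C7 methylene), C9/C11 bis(triethylsilyl) ether | C=C1C[C@@H](O[Si](CC)(CC)CC)[C@@H]2[C@H](/C=C(/C)CCC1=O)[C@@H](C(C)C)CC[C@@]2(C)O[Si](CC)(CC)CC
F7 | step 12 | C2 aldehyde as 16 with alkenyl bromide in place of iodide | C=C(Br)C[C@@H](O[Si](CC)(CC)CC)[C@H]1[C@](C)(O[Si](CC)(CC)CC)CC[C@H](C(C)C)[C@H]1C=O
F8 | step 12 | Z allylic alcohol as 18 with alkenyl bromide in place of iodide | C=C(Br)C[C@@H](O[Si](CC)(CC)CC)[C@H]1[C@](C)(O[Si](CC)(CC)CC)CC[C@H](C(C)C)[C@H]1/C=C(/C)CO
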